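**Retrosynthetic overview**
- The δ-lactone comes from a Baeyer–Villiger ring expansion of a 2,2,4,4-tetrasubstituted cyclopentanone; the quaternary carbon migrates to oxygen with retention and becomes the C6–O stereocentre.
- The cyclopentanone comes from a desymmetrising protio-semipinacol ring expansion (1,2-shift of a ring CH2) of an achiral cis-1-alkenyl-3-methyl-3-silyloxycyclobutanol; this one step sets both stereocentres.
- The cyclobutanol comes from a 2-lithio-1-alkene and 3-methyl-3-silyloxycyclobutanone.
- The side chain comes from 6-chlorohexyne (hydrozirconation/benzylation gives the E-olefin), a C4 dihalide and 2,3-dibromopropene, joined by two Cu-catalysed Grignard couplings.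
- Ring order: cyclobutane (bought) → cyclopentanone → δ-lactone.

Assumption: 3-hydroxy-3-methylcyclobutan-1-one is taken as a catalogue building block, and the antipode of the chiral acid that gives the (2R,4R)-ketone is found by experiment (its mirror image gives the enantiomer).

**Step 1**
Reactants: 1 6-chlorohex-1-yne; 2 benzyl bromide
Product: 4 [(2E)-7-chlorohept-2-en-1-yl]benzene, via (E)-6-chlorohex-1-enylzirconocene chloride 3 (not isolated)
Conditions: Cp2Zr(H)Cl (1.1 equiv), THF, rt; then 2, Pd(PPh3)4 (3 mol %), ZnCl2 (cat.), THF, rt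
Reagents that add atoms: none
Why: syn-hydrozirconation (Schwartz) places Zr on the terminal carbon and the Pd-catalysed alkenyl–benzyl Negishi-type coupling goes with retention, so only the E-olefin forms, while the alkyl chloride is inert to both.

**Step 2**
Reactants: 4 [(2E)-7-chlorohept-2-en-1-yl]benzene; 5 1-bromo-4-chlorobutane
Product: 7 [(2E)-11-chloroundec-2-en-1-yl]benzene, via (5E)-7-phenylhept-5-enylmagnesium chloride 6 (not isolated)
Conditions: Mg, I2 (cat.), THF, reflux; then 5, Li2CuCl4 (3 mol %), THF, −10 °C → rt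
Reagents that add atoms: none
Why: Kochi-type Cu-catalysed sp3–sp3 Grignard coupling in which bromide is displaced selectively over chloride, leaving a new primary chloride for the next homologation.

**Step 3**
Reactants: 7 [(2E)-11-chloroundec-2-en-1-yl]benzene; 8 2,3-dibromoprop-1-ene
Product: 10 [(2E)-13-bromotetradeca-2,13-dien-1-yl]benzene, via (9E)-11-phenylundec-9-enylmagnesium chloride 9 (not isolated)
Conditions: Mg, THF, reflux; then 8, CuI (5 mol %), THF, −20 → 0 °C
Reagents that add atoms: none
Why: Cu-catalysed allylic substitution of 2,3-dibromopropene by a Grignard reagent (SN2 and SN2′ give the same 2-bromo-1-alkene), and the vinylic C–Br does not react without Ni or Pd.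

**Step 4**
Reactants: 11 3-hydroxy-3-methylcyclobutan-1-one
Product: 12 3-methyl-3-[(triethylsilyl)oxy]cyclobutan-1-one
Conditions: TESCl, imidazole, DMAP (cat.), DMF, 0 °C → rt
Reagents that add atoms: chlorotriethylsilane CC[Si](Cl)(CC)CC
Why: standard silylation of a tertiary alcohol, needed because the free β-alkoxide of a cyclobutanone would ring-open by retro-aldol under the basic conditions of step 5.

**Step 5**
Reactants: 10 [(2E)-13-bromotetradeca-2,13-dien-1-yl]benzene; 12 3-methyl-3-[(triethylsilyl)oxy]cyclobutan-1-one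
Product: 15 cis-3-methyl-1-[(12E)-14-phenyltetradeca-1,12-dien-2-yl]-3-[(triethylsilyl)oxy]cyclobutan-1-ol (OH and OSiEt3 on the same ring face; achiral), via (12E)-14-phenyltetradeca-1,12-dien-2-yllithium 13 (not isolated), via lithium alkoxide 14 (not isolated)
Conditions: 10, t-BuLi (2.0 equiv), Et2O, −78 °C; then 12, −78 °C; sat. aq. NH4Cl
Reagents that add atoms: none
Why: Br–Li exchange followed by 1,2-addition to the strained ketone, with the alkenyllithium expected to attack the face anti to the pseudo-axial OSiEt3 (steric and dipole control, as in additions to 3-alkoxycyclobutanones), which gives the 1,3-cis O/O isomer; the minor trans isomer is removed by chromatography.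

**Step 6**
Reactants: 15 cis-3-methyl-1-[(12E)-14-phenyltetradeca-1,12-dien-2-yl]-3-[(triethylsilyl)oxy]cyclobutan-1-ol
Product: 16 (2R,4R)-2,4-dimethyl-2-[(10E)-12-phenyldodec-10-en-1-yl]-4-[(triethylsilyl)oxy]cyclopentan-1-one
Conditions: confined chiral imidodiphosphorimidate (IDPi) Brønsted acid (5 mol %, antipode chosen by experiment), CHCl3/cyclohexane 1:1, 5 Å MS, −40 °C
Reagents that add atoms: none
Why: Proposed new method: an enantioselective desymmetrising protio-semipinacol ring expansion in which the chiral acid protonates the terminal CH2 of the 1,1-disubstituted olefin while its anion stays hydrogen-bonded to the cyclobutanol O–H, which holds the =CH2 syn to the O–H, and the developing tertiary cation is captured by 1,2-shift of one of the two enantiotopic ring CH2 groups selected by the chiral pocket, so that the migration terminus becomes the C2 quaternary centre and C4 becomes stereogenic in the same event; with the cis-O/O substrate the syn rotamer places the new CH3 on the face of the C4–OSi group (2,4-trans-dimethyl), strain release makes the shift irreversible, and the 1,2-disubstituted chain olefin is far less basic than the 1,1-disubstituted one; the closest known reaction types are chiral-acid protio-semipinacol expansions of alkenyl cyclopropanols and IDPi-catalysed Wagner–Meerwein ring expansions of purely aliphatic alkenyl cycloalkanes.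

**Step 7**
Reactants: 16 (2R,4R)-2,4-dimethyl-2-[(10E)-12-phenyldodec-10-en-1-yl]-4-[(triethylsilyl)oxy]cyclopentan-1-one
Product: 18 trisphaerolide A, (4R,6R)-4-hydroxy-4,6-dimethyl-6-[(10E)-12-phenyldodec-10-en-1-yl]oxan-2-one, via triethylsilyl-protected lactone 17 (not isolated)
Conditions: Me3SiOOSiMe3 (2.5 equiv), SnCl4 (0.3 equiv), trans-cyclohexane-1,2-diamine (0.3 equiv), 4 Å MS, CH2Cl2, 0 °C → rt; aq. Na2S2O3 wash; crude in THF, HF·pyridine, 0 °C → rt
Reagents that add atoms: bis(trimethylsilyl) peroxide C[Si](C)(C)OO[Si](C)(C)C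
Why: Baeyer–Villiger oxidation in which the quaternary α-carbon migrates to oxygen with retention, so C2 (R) of the ketone becomes C6 (R) of the lactone; the silyl peroxide/Lewis acid system oxidises ketones without epoxidising isolated C=C bonds, and HF then cleaves the tertiary silyl ether without touching the β-hydroxy lactone.

**Compound list**
1 | 6-chlorohex-1-yne | C#CCCCCCl | starting material
2 | benzyl bromide | BrCc1ccccc1 | starting material
3 | chlorido[(1E)-6-chlorohex-1-en-1-yl]zirconocene | ClCCCC/C=C/[Zr](Cl)(C1C=CC=C1)C1C=CC=C1 | intermediate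
4 | [(2E)-7-chlorohept-2-en-1-yl]benzene | ClCCCC/C=C/Cc1ccccc1 | intermediate
5 | 1-bromo-4-chlorobutane | ClCCCCBr | starting material
6 | [(5E)-7-phenylhept-5-en-1-yl]magnesium chloride | Cl[Mg]CCCC/C=C/Cc1ccccc1 | intermediate
7 | [(2E)-11-chloroundec-2-en-1-yl]benzene | ClCCCCCCCC/C=C/Cc1ccccc1 | intermediate
8 | 2,3-dibromoprop-1-ene | C=C(Br)CBr | starting material
9 | [(9E)-11-phenylundec-9-en-1-yl]magnesium chloride | Cl[Mg]CCCCCCCC/C=C/Cc1ccccc1 | intermediate
10 | [(2E)-13-bromotetradeca-2,13-dien-1-yl]benzene | C=C(Br)CCCCCCCCC/C=C/Cc1ccccc1 | intermediate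
11 | 3-hydroxy-3-methylcyclobutan-1-one | CC1(O)CC(=O)C1 | starting material
12 | 3-methyl-3-[(triethylsilyl)oxy]cyclobutan-1-one | CC1(O[Si](CC)(CC)CC)CC(=O)C1 | intermediate
13 | [(12E)-14-phenyltetradeca-1,12-dien-2-yl]lithium | [Li]C(=C)CCCCCCCCC/C=C/Cc1ccccc1 | intermediate
14 | lithium cis-3-methyl-1-[(12E)-14-phenyltetradeca-1,12-dien-2-yl]-3-[(triethylsilyl)oxy]cyclobutan-1-olate | [Li]O[C@]1(C(=C)CCCCCCCCC/C=C/Cc2ccccc2)C[C@](C)(O[Si](CC)(CC)CC)C1 | intermediate
15 | cis-3-methyl-1-[(12E)-14-phenyltetradeca-1,12-dien-2-yl]-3-[(triethylsilyl)oxy]cyclobutan-1-ol (OH cis to OSiEt3) | O[C@]1(C(=C)CCCCCCCCC/C=C/Cc2ccccc2)C[C@](C)(O[Si](CC)(CC)CC)C1 | intermediate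
16 | (2R,4R)-2,4-dimethyl-2-[(10E)-12-phenyldodec-10-en-1-yl]-4-[(triethylsilyl)oxy]cyclopentan-1-one | C[C@]1(O[Si](CC)(CC)CC)CC(=O)[C@](C)(CCCCCCCCC/C=C/Cc2ccccc2)C1 | intermediate
17 | (4R,6R)-4,6-dimethyl-6-[(10E)-12-phenyldodec-10-en-1-yl]-4-[(triethylsilyl)oxy]oxan-2-one | C[C@]1(O[Si](CC)(CC)CC)CC(=O)O[C@](C)(CCCCCCCCC/C=C/Cc2ccccc2)C1 | intermediate
18 | trisphaerolide A, (4R,6R)-4-hydroxy-4,6-dimethyl-6-[(10E)-12-phenyldodec-10-en-1-yl]oxan-2-one | C[C@]1(O)CC(=O)O[C@](C)(CCCCCCCCC/C=C/Cc2ccccc2)C1 | target

**Step count and risks**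
Total steps: 7. Longest linear sequence: 6 (steps 1, 2, 3, 5, 6, 7).

Most likely to fail, step 6 (the proposed new ring expansion): the acid may give low enantio- or diastereoselectivity, or isomerise the olefin instead. The fallback sets out from 15 and uses known chemistry. A classical achiral acid-mediated alkenylcyclobutanol → cyclopentanone rearrangement (Tf2NH 5 mol % or TsOH, CH2Cl2, 0 °C) gives 2,4-dimethyl-2-[(10E)-12-phenyldodec-10-en-1-yl]-4-[(triethylsilyl)oxy]cyclopentan-1-one as a stereoisomer mixture F1. The diastereomers are separated on silica and the 2,4-trans-dimethyl racemate is resolved by preparative chiral-phase HPLC/SFC. The route is rejoined at 16.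

Second, step 7 (Baeyer–Villiger next to a quaternary centre in the presence of the chain olefin): the hindered ketone may react too slowly with the silyl peroxide. The fallback sets out from 16 and gives up chemoselectivity. Excess mCPBA/NaHCO3 in CH2Cl2 performs the Baeyer–Villiger and also epoxidises the olefin, giving (4R,6R)-6-[9-(3-benzyloxiran-2-yl)nonyl]-4,6-dimethyl-4-[(triethylsilyl)oxy]oxan-2-one (trans-epoxide, both diastereomers) F2. Stereospecific deoxygenation with retention (NaI, (CF3CO)2O, THF/MeCN, 0 °C → rt) restores the E-olefin. The route is rejoined at 17, which is desilylated as in step 7.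

Third, step 5 (addition of a basic alkenyllithium to a β-silyloxy cyclobutanone): enolisation or silanolate elimination may compete, or the cis selectivity may be incomplete, at the cost of the advanced bromide 10. The fallback sets out from 12 and 7 and attaches the chain after the ring–alkene bond. Isopropenylmagnesium bromide with CeCl3 (THF, −78 °C) adds to 12 to give cis-3-methyl-1-(prop-1-en-2-yl)-3-[(triethylsilyl)oxy]cyclobutan-1-ol F3, a small compound that is easily freed of its trans isomer. Chloride 7 is converted with NaI in refluxing acetone into [(2E)-11-iodoundec-2-en-1-yl]benzene F4. The alkoxide-directed allylic dianion of F3 (n-BuLi 2.2 equiv, TMEDA, Et2O/hexane, 0 °C) is alkylated with F4 at −78 °C. The route is rejoined at 15.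

**Further compounds**
F1 | step 6 | 2,4-dimethyl-2-[(10E)-12-phenyldodec-10-en-1-yl]-4-[(triethylsilyl)oxy]cyclopentan-1-one, mixture of stereoisomers | CC1(O[Si](CC)(CC)CC)CC(=O)C(C)(CCCCCCCCC/C=C/Cc2ccccc2)C1
F2 | step 7 | (4R,6R)-6-[9-(3-benzyloxiran-2-yl)nonyl]-4,6-dimethyl-4-[(triethylsilyl)oxy]oxan-2-one, trans-epoxide, both diastereomers | C[C@]1(O[Si](CC)(CC)CC)CC(=O)O[C@](C)(CCCCCCCCCC2OC2Cc2ccccc2)C1
F3 | step 5 | cis-3-methyl-1-(prop-1-en-2-yl)-3-[(triethylsilyl)oxy]cyclobutan-1-ol (OH cis to OSiEt3) | O[C@]1(C(C)=C)C[C@](C)(O[Si](CC)(CC)CC)C1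
F4 | step 5 | [(2E)-11-iodoundec-2-en-1-yl]benzene | ICCCCCCCC/C=C/Cc1ccccc1
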